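The flavonol is cut at O1–C8a of ring C. C8a is flanked by the methoxy-bearing C8 and by C4a, which carries the C4 carbonyl. An iodide on C8a therefore faces the enolate oxygen on C2 of a 2-oxygenated 1,3-diketone. One copper-catalysed intramolecular O-arylation then closes the pyranone with every oxygen substituent already in place. The precursor is a 1-(2-iodoaryl)-2-(methoxymethoxy)-3-aryl-1,3-diketone with benzyl ethers on the future O5 and O7 and MOM ethers on O3 and O4'. Its iodine comes ready-made from 5-iodovanillin, and aldol addition plus oxidation assembles the diketone. Hydrogenolysis, selective 7-O-prenylation and mild acetal cleavage complete the synthesis.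

Key step: step 12

Assumption: the target has no stereocentre, so the aldol adduct is carried on as a racemic mixture of diastereomers and the diketone as a racemate.

Design choices:
- (a) The iodine is not installed by a late C–H iodination. On a 2,4-dialkoxy-5-methoxybenzoyl ring, the electrophilic iodine sources such reactions need would rather attack the carbon between the two benzyloxy groups (future C6) or the carboxyl-bearing ipso carbon. In 5-iodovanillin the three neighbouring carbons bearing I, O and O already map onto C8a, C8 and C7, and the formyl carbon marks the future O5.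
- (b) The diketone is built from the aldehyde. This avoids O-acylation of an enolate by a doubly ortho-substituted aroyl chloride.
- (c) The benzyl/MOM pattern of the precursor is kept. The MOM group on O3 also blocks closure to a five-membered benzofuranone.

Step 1
Reactants: 1 5-iodovanillin (4-hydroxy-3-iodo-5-methoxybenzaldehyde)
Product: 2 3,4-dihydroxy-5-iodobenzaldehyde
Conditions: AlCl3 (1.2 equiv), pyridine (4.5 equiv), CH2Cl2, reflux; then 2 M aq. HCl
Reagents that add atoms: none
Why: Lewis-acid-assisted demethylation of a guaiacol: the aluminium phenolate formed at the free 4-OH chelates the adjacent methoxy oxygen and pyridine takes the methyl group by SN2 attack, a standard operation on 5-halovanillins that touches neither the aldehyde nor the iodide.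

Step 2
Reactants: 2 3,4-dihydroxy-5-iodobenzaldehyde
Product: 3 3-hydroxy-5-iodo-4-methoxybenzaldehyde
Conditions: MeI (1.1 equiv), Li2CO3 (1.2 equiv), DMF, 45 °C
Reagents that add atoms: iodomethane, CI
Why: Regioselective Williamson etherification: the 4-OH is para to the formyl group and ortho to iodine and therefore much the more acidic of the two, so the weak base Li2CO3 generates only that phenoxide and the small electrophile caps it, the established selectivity pattern of 3,4-dihydroxybenzaldehydes.

Step 3
Reactants: 3 3-hydroxy-5-iodo-4-methoxybenzaldehyde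
Product: 4 3-(benzyloxy)-5-iodo-4-methoxybenzaldehyde
Conditions: BnBr (1.1 equiv), K2CO3, DMF, rt
Reagents that add atoms: benzyl bromide, BrCc1ccccc1
Why: Williamson etherification of the only remaining phenol, which fixes the future O7 as a hydrogenolysable ether distinct from the O8 methyl group.

Step 4
Reactants: 4 3-(benzyloxy)-5-iodo-4-methoxybenzaldehyde
Product: 6 3-(benzyloxy)-5-iodo-4-methoxyphenol, via aryl formate 5 (not isolated)
Conditions: mCPBA (1.5 equiv), CH2Cl2, rt; aq. Na2SO3/NaHCO3 wash; then K2CO3 (cat.), MeOH, rt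
Reagents that add atoms: 3-chloroperbenzoic acid (mCPBA), O=C(OO)c1cccc(Cl)c1
Why: Baeyer–Villiger oxidation: the para-methoxy, meta-benzyloxy aryl group migrates in the Criegee adduct in preference to hydride, the crude formate is methanolysed directly, and the sulfite wash would return any iodine that had been oxidised to the trivalent state.

Step 5
Reactants: 6 3-(benzyloxy)-5-iodo-4-methoxyphenol
Product: 7 1,5-bis(benzyloxy)-3-iodo-2-methoxybenzene
Conditions: BnBr (1.1 equiv), K2CO3, DMF, rt
Reagents that add atoms: benzyl bromide, BrCc1ccccc1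
Why: Williamson etherification of the new phenol, the future O5, giving the same benzyl mask as on O7 so that both fall in one later operation.

Step 6
Reactants: 7 1,5-bis(benzyloxy)-3-iodo-2-methoxybenzene
Product: 9 2,4-bis(benzyloxy)-6-iodo-5-methoxybenzaldehyde, via iminium chloride 8 (not isolated)
Conditions: POCl3 (2 equiv), DMF, 0 to 65 °C; then ice–water, rt
Reagents that add atoms: N,N-dimethylformamide, CN(C)C=O; water, O
Why: Vilsmeier–Haack formylation: the chloroiminium ion attacks the carbon that is para to one benzyloxy group and ortho to the other, the regiochemistry known for 1-halo-3,5-dialkoxybenzenes, whereas the site between the two benzyloxy groups has only ortho activation and is screened by both benzyl groups, and the iodine-bearing carbon is meta to both donors and so safe from ipso attack.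

Step 7
Reactants: 10 acetovanillone (1-(4-hydroxy-3-methoxyphenyl)ethan-1-one)
Product: 11 2-bromo-1-(4-hydroxy-3-methoxyphenyl)ethan-1-one
Conditions: CuBr2 (2.1 equiv), EtOAc–CHCl3 1:1, reflux
Reagents that add atoms: copper dibromide CuBr2, [Cu+2].[Br-].[Br-]
Why: Heterogeneous α-bromination of an aryl methyl ketone with CuBr2, which brominates through the copper-bound enol and stops at the monobromide without nuclear bromination of the free phenol.

Step 8
Reactants: 11 2-bromo-1-(4-hydroxy-3-methoxyphenyl)ethan-1-one
Product: 13 2-hydroxy-1-(4-hydroxy-3-methoxyphenyl)ethan-1-one, via formate ester 12 (not isolated)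
Conditions: HCO2Na (3 equiv), EtOH–H2O 3:1, reflux
Reagents that add atoms: sodium formate, [Na+].[O-]C=O
Why: SN2 displacement of the phenacyl bromide by formate followed by hydrolysis of the labile formate ester in the same pot, under a buffer too weakly basic to ionise the phenol and start O-alkylation.

Step 9
Reactants: 13 2-hydroxy-1-(4-hydroxy-3-methoxyphenyl)ethan-1-one
Product: 14 2-(methoxymethoxy)-1-[3-methoxy-4-(methoxymethoxy)phenyl]ethan-1-one
Conditions: MOMCl (3 equiv), i-Pr2NEt (4 equiv), CH2Cl2, 0 °C to rt
Reagents that add atoms: chloromethyl methyl ether (MOMCl), COCCl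
Why: Double acetal formation (MOM etherification): the hindered amine base lets the phenol and the primary α-ketol hydroxyl both be alkylated by MOMCl in one operation without enolising the ketone.

Step 10
Reactants: 14 2-(methoxymethoxy)-1-[3-methoxy-4-(methoxymethoxy)phenyl]ethan-1-one; 9 2,4-bis(benzyloxy)-6-iodo-5-methoxybenzaldehyde
Product: 16 3-[2,4-bis(benzyloxy)-6-iodo-5-methoxyphenyl]-3-hydroxy-2-(methoxymethoxy)-1-[3-methoxy-4-(methoxymethoxy)phenyl]propan-1-one (racemic syn/anti mixture), via lithium enolate 15 (not isolated)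
Conditions: LiN(SiMe3)2 (1.1 equiv), THF, −78 °C; then 9 in THF, −78 °C; AcOH quench at −78 °C
Reagents that add atoms: none
Why: Directed crossed aldol addition of a preformed lithium enolate to a non-enolisable aldehyde, free of halogen–metal exchange because no alkyllithium is present and quenched cold to forestall retro-aldol; the two new stereocentres form without control, which does not matter because both become sp2 carbons in steps 11 and 12.

Step 11
Reactants: 16 the aldol adduct (racemic syn/anti mixture)
Product: 17 1-[2,4-bis(benzyloxy)-6-iodo-5-methoxyphenyl]-2-(methoxymethoxy)-3-[3-methoxy-4-(methoxymethoxy)phenyl]propane-1,3-dione (racemic, enolisable)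
Conditions: IBX (3 equiv), EtOAc, 75 °C
Reagents that add atoms: none
Why: IBX oxidation of a β-hydroxy ketone to the 1,3-diketone, a neutral method known to stop at the diketone and compatible with aryl iodide, benzyl ethers and MOM acetals; it removes one stereocentre and leaves the other as an enolisable racemic centre.

Step 12
Reactants: 17 1-[2,4-bis(benzyloxy)-6-iodo-5-methoxyphenyl]-2-(methoxymethoxy)-3-[3-methoxy-4-(methoxymethoxy)phenyl]propane-1,3-dione
Product: 18 5,7-bis(benzyloxy)-8-methoxy-3-(methoxymethoxy)-2-[3-methoxy-4-(methoxymethoxy)phenyl]-4H-chromen-4-one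
Conditions: CuI (10 mol %), 1,10-phenanthroline (20 mol %), K3PO4 (2 equiv), 4 Å molecular sieves, DMF, 90 °C, Ar
Reagents that add atoms: none
Why: K3PO4 removes the proton on the central carbon (future C3), the enolate formed toward the ring B carbonyl binds phenanthroline-ligated monovalent copper through its oxygen, oxidative addition of the adjacent C8a–I bond gives a seven-membered trivalent-copper metallacycle, and reductive elimination forms O1–C8a. The closest known reaction is the Ullmann-type, copper-catalysed intramolecular O-arylation of 1-(2-haloaryl)-1,3-diketones to flavones and chromones. Ring C closes as a six-membered ring by attack of a tethered oxygen on an sp2 carbon whose leaving group lies outside the new ring (6-exo mode), and formation of the conjugated 4-pyranone makes the closure irreversible. No stereocentre is created, and the racemic centre of 17 disappears as C3 becomes sp2. The step needs O- over C-arylation and the correct oxygen: arylation at C3 or through the C4 carbonyl oxygen would demand a four-membered ring, and the C3 oxygen, which could otherwise close a five-membered benzofuranone, is blocked as its MOM ether. The ortho acyl group holds copper next to the hindered iodide, and the methyl, benzyl and MOM ethers are inert to CuI and K3PO4.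

Step 13
Reactants: 18 5,7-bis(benzyloxy)-8-methoxy-3-(methoxymethoxy)-2-[3-methoxy-4-(methoxymethoxy)phenyl]-4H-chromen-4-one
Product: 19 5,7-dihydroxy-8-methoxy-3-(methoxymethoxy)-2-[3-methoxy-4-(methoxymethoxy)phenyl]-4H-chromen-4-one
Conditions: H2 (1 atm), Pd/C (10 wt % Pd), EtOAc–MeOH, rt
Reagents that add atoms: none
Why: Catalytic hydrogenolysis of two aryl benzyl ethers, carried out before any alkene is present; MOM acetals, methyl ethers and the tetrasubstituted cross-conjugated C2=C3 bond are inert at atmospheric pressure.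

Step 14
Reactants: 19 5,7-dihydroxy-8-methoxy-3-(methoxymethoxy)-2-[3-methoxy-4-(methoxymethoxy)phenyl]-4H-chromen-4-one; 20 prenyl bromide (1-bromo-3-methylbut-2-ene)
Product: 21 5-hydroxy-8-methoxy-3-(methoxymethoxy)-2-[3-methoxy-4-(methoxymethoxy)phenyl]-7-[(3-methylbut-2-en-1-yl)oxy]-4H-chromen-4-one
Conditions: 20 (1.1 equiv), K2CO3 (1.2 equiv), acetone, rt to 45 °C
Reagents that add atoms: none
Why: Regioselective Williamson etherification: the 7-OH is the acidic, vinylogous carboxylic acid hydroxyl, while the 5-OH is tied up in a hydrogen bond to the C4 carbonyl and stays unreactive toward one equivalent of prenyl bromide under K2CO3, the standard selectivity of 5,7-dihydroxyflavones.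

Step 15
Reactants: 21 5-hydroxy-8-methoxy-3-(methoxymethoxy)-2-[3-methoxy-4-(methoxymethoxy)phenyl]-7-[(3-methylbut-2-en-1-yl)oxy]-4H-chromen-4-one
Product: 22 3,5-dihydroxy-2-(4-hydroxy-3-methoxyphenyl)-8-methoxy-7-[(3-methylbut-2-en-1-yl)oxy]-4H-chromen-4-one (target, CNP0210396.0)
Conditions: conc. aq. HCl (cat., about 0.3 M final), MeOH–THF, 25–35 °C, monitored; NaHCO3 quench
Reagents that add atoms: none
Why: Acid-catalysed transacetalisation: both MOM acetals ionise through the strongly stabilised methoxymethyl oxocarbenium ion and are trapped by methanol far faster than the prenyl aryl ether can ionise to a dimethylallyl cation, so dilute acid near room temperature with early quenching should free O3 and O4' and leave the 7-O-prenyl group and its double bond intact.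

Compound list
1 | 5-iodovanillin (4-hydroxy-3-iodo-5-methoxybenzaldehyde) | COc1cc(C=O)cc(I)c1O | starting material
2 | 3,4-dihydroxy-5-iodobenzaldehyde | Oc1cc(C=O)cc(I)c1O | intermediate
3 | 3-hydroxy-5-iodo-4-methoxybenzaldehyde | COc1c(O)cc(C=O)cc1I | intermediate
4 | 3-(benzyloxy)-5-iodo-4-methoxybenzaldehyde | COc1c(I)cc(C=O)cc1OCc1ccccc1 | intermediate
5 | 3-(benzyloxy)-5-iodo-4-methoxyphenyl formate (not isolated) | O=COc1cc(I)c(OC)c(OCc2ccccc2)c1 | intermediate
6 | 3-(benzyloxy)-5-iodo-4-methoxyphenol | Oc1cc(I)c(OC)c(OCc2ccccc2)c1 | intermediate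
7 | 1,5-bis(benzyloxy)-3-iodo-2-methoxybenzene | COc1c(I)cc(OCc2ccccc2)cc1OCc1ccccc1 | intermediate
8 | [2,4-bis(benzyloxy)-6-iodo-5-methoxyphenyl]methylidene(dimethyl)ammonium chloride (not isolated) | C[N+](C)=Cc1c(I)c(OC)c(OCc2ccccc2)cc1OCc1ccccc1.[Cl-] | intermediate
9 | 2,4-bis(benzyloxy)-6-iodo-5-methoxybenzaldehyde | O=Cc1c(I)c(OC)c(OCc2ccccc2)cc1OCc1ccccc1 | intermediate
10 | acetovanillone | CC(=O)c1ccc(O)c(OC)c1 | starting material
11 | 2-bromo-1-(4-hydroxy-3-methoxyphenyl)ethan-1-one | O=C(CBr)c1ccc(O)c(OC)c1 | intermediate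
12 | 2-(4-hydroxy-3-methoxyphenyl)-2-oxoethyl formate (not isolated) | O=COCC(=O)c1ccc(O)c(OC)c1 | intermediate
13 | 2-hydroxy-1-(4-hydroxy-3-methoxyphenyl)ethan-1-one | O=C(CO)c1ccc(O)c(OC)c1 | intermediate
14 | 2-(methoxymethoxy)-1-[3-methoxy-4-(methoxymethoxy)phenyl]ethan-1-one | COCOCC(=O)c1ccc(OCOC)c(OC)c1 | intermediate
15 | lithium enolate of 14 (not isolated; geometry of no consequence) | [Li+].[O-]C(=COCOC)c1ccc(OCOC)c(OC)c1 | intermediate
16 | 3-[2,4-bis(benzyloxy)-6-iodo-5-methoxyphenyl]-3-hydroxy-2-(methoxymethoxy)-1-[3-methoxy-4-(methoxymethoxy)phenyl]propan-1-one (racemic syn/anti mixture) | COCOc1ccc(C(=O)C(OCOC)C(O)c2c(I)c(OC)c(OCc3ccccc3)cc2OCc2ccccc2)cc1OC | intermediate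
17 | 1-[2,4-bis(benzyloxy)-6-iodo-5-methoxyphenyl]-2-(methoxymethoxy)-3-[3-methoxy-4-(methoxymethoxy)phenyl]propane-1,3-dione (racemic) | COCOc1ccc(C(=O)C(OCOC)C(=O)c2c(I)c(OC)c(OCc3ccccc3)cc2OCc2ccccc2)cc1OC | intermediate
18 | 5,7-bis(benzyloxy)-8-methoxy-3-(methoxymethoxy)-2-[3-methoxy-4-(methoxymethoxy)phenyl]-4H-chromen-4-one | COCOc1ccc(-c2oc3c(OC)c(OCc4ccccc4)cc(OCc4ccccc4)c3c(=O)c2OCOC)cc1OC | intermediate
19 | 5,7-dihydroxy-8-methoxy-3-(methoxymethoxy)-2-[3-methoxy-4-(methoxymethoxy)phenyl]-4H-chromen-4-one | COCOc1ccc(-c2oc3c(OC)c(O)cc(O)c3c(=O)c2OCOC)cc1OC | intermediate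
20 | prenyl bromide (1-bromo-3-methylbut-2-ene) | CC(C)=CCBr | starting material
21 | 5-hydroxy-8-methoxy-3-(methoxymethoxy)-2-[3-methoxy-4-(methoxymethoxy)phenyl]-7-[(3-methylbut-2-en-1-yl)oxy]-4H-chromen-4-one | COCOc1ccc(-c2oc3c(OC)c(OCC=C(C)C)cc(O)c3c(=O)c2OCOC)cc1OC | intermediate
22 | 3,5-dihydroxy-2-(4-hydroxy-3-methoxyphenyl)-8-methoxy-7-[(3-methylbut-2-en-1-yl)oxy]-4H-chromen-4-one | COc1cc(-c2oc3c(OC)c(OCC=C(C)C)cc(O)c3c(=O)c2O)ccc1O | target

Total step count: 15 steps.
Longest linear sequence: 12 steps (steps 1–6 and 10–15, from 5-iodovanillin); steps 7–9 form the ring B branch.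

Steps most likely to fail

Step 12 (key step).
- What may go wrong: the crowded 2-alkoxy diketone enolises reluctantly, so base-induced retro-Claisen cleavage or reductive loss of iodine may outrun C–O bond formation.
- Fallback: it sets out from 9 and 10, comes back at 18, and leaves the C3 oxygen out until ring C exists. Acetovanillone 10 is protected with MOMCl and i-Pr2NEt as 1-[3-methoxy-4-(methoxymethoxy)phenyl]ethan-1-one F1. The lithium enolate of this ketone adds to aldehyde 9 to give racemic 3-[2,4-bis(benzyloxy)-6-iodo-5-methoxyphenyl]-3-hydroxy-1-[3-methoxy-4-(methoxymethoxy)phenyl]propan-1-one F2. IBX oxidation gives the C3-unsubstituted, fully enolised 1-[2,4-bis(benzyloxy)-6-iodo-5-methoxyphenyl]-3-[3-methoxy-4-(methoxymethoxy)phenyl]propane-1,3-dione F3, which belongs to the substrate class for which the copper closure is established. CuI, 1,10-phenanthroline and K3PO4 then give 5,7-bis(benzyloxy)-8-methoxy-2-[3-methoxy-4-(methoxymethoxy)phenyl]-4H-chromen-4-one F4. Dimethyldioxirane in acetone–CH2Cl2 at 0 °C epoxidises C2=C3, and the epoxide opens on silica gel to 5,7-bis(benzyloxy)-3-hydroxy-8-methoxy-2-[3-methoxy-4-(methoxymethoxy)phenyl]-4H-chromen-4-one F5. MOMCl and i-Pr2NEt convert this compound into 18.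

Step 15.
- What may go wrong: acid-induced ionisation of the prenyl aryl ether (loss of the prenyl group), or addition of solvent across its double bond, may compete with acetal cleavage.
- Fallback: it sets out from 18, comes back at 22, and uses acid only before the prenyl group exists, so the last step is basic. HCl in MeOH at 50 °C strips both MOM groups of 18 to give 5,7-bis(benzyloxy)-3-hydroxy-2-(4-hydroxy-3-methoxyphenyl)-8-methoxy-4H-chromen-4-one F6. Ac2O in pyridine gives 4-[3-(acetyloxy)-5,7-bis(benzyloxy)-8-methoxy-4-oxo-4H-chromen-2-yl]-2-methoxyphenyl acetate F7. Hydrogenolysis (H2, Pd/C, EtOAc) gives 4-[3-(acetyloxy)-5,7-dihydroxy-8-methoxy-4-oxo-4H-chromen-2-yl]-2-methoxyphenyl acetate F8. A Mitsunobu reaction with 3-methylbut-2-en-1-ol, PPh3 and DIAD in THF etherifies only the acidic 7-OH under neutral conditions and gives 4-{3-(acetyloxy)-5-hydroxy-8-methoxy-7-[(3-methylbut-2-en-1-yl)oxy]-4-oxo-4H-chromen-2-yl}-2-methoxyphenyl acetate F9. Catalytic K2CO3 in MeOH at 0 °C under argon removes both acetates and gives 22.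

Step 10.
- What may go wrong: reversal of the aldol addition at the crowded, electron-rich aldehyde may leave low conversion.
- Fallback: it sets out from 9, uses 14, comes back at 17, and replaces the reversible addition by an irreversible C-acylation. Pinnick oxidation of 9 (NaClO2, NaH2PO4, 2-methylbut-2-ene, t-BuOH–H2O) gives 2,4-bis(benzyloxy)-6-iodo-5-methoxybenzoic acid F10. Oxalyl chloride with catalytic DMF gives 2,4-bis(benzyloxy)-6-iodo-5-methoxybenzoyl chloride F11. Soft enolisation of 14 with MgBr2·OEt2 and i-Pr2NEt in CH2Cl2, where the magnesium chelate of the α-alkoxy ketone favours carbon over oxygen attack, acylates it with this chloride directly to 17.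

Further compounds
F1 | step 12 | 1-[3-methoxy-4-(methoxymethoxy)phenyl]ethan-1-one | CC(=O)c1ccc(OCOC)c(OC)c1
F2 | step 12 | 3-[2,4-bis(benzyloxy)-6-iodo-5-methoxyphenyl]-3-hydroxy-1-[3-methoxy-4-(methoxymethoxy)phenyl]propan-1-one (racemic) | COCOc1ccc(C(=O)CC(O)c2c(I)c(OC)c(OCc3ccccc3)cc2OCc2ccccc2)cc1OC
F3 | step 12 | 1-[2,4-bis(benzyloxy)-6-iodo-5-methoxyphenyl]-3-[3-methoxy-4-(methoxymethoxy)phenyl]propane-1,3-dione | COCOc1ccc(C(=O)CC(=O)c2c(I)c(OC)c(OCc3ccccc3)cc2OCc2ccccc2)cc1OC
F4 | step 12 | 5,7-bis(benzyloxy)-8-methoxy-2-[3-methoxy-4-(methoxymethoxy)phenyl]-4H-chromen-4-one | COCOc1ccc(-c2cc(=O)c3c(OCc4ccccc4)cc(OCc4ccccc4)c(OC)c3o2)cc1OC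
F5 | step 12 | 5,7-bis(benzyloxy)-3-hydroxy-8-methoxy-2-[3-methoxy-4-(methoxymethoxy)phenyl]-4H-chromen-4-one | COCOc1ccc(-c2oc3c(OC)c(OCc4ccccc4)cc(OCc4ccccc4)c3c(=O)c2O)cc1OC
F6 | step 15 | 5,7-bis(benzyloxy)-3-hydroxy-2-(4-hydroxy-3-methoxyphenyl)-8-methoxy-4H-chromen-4-one | COc1cc(-c2oc3c(OC)c(OCc4ccccc4)cc(OCc4ccccc4)c3c(=O)c2O)ccc1O
F7 | step 15 | 4-[3-(acetyloxy)-5,7-bis(benzyloxy)-8-methoxy-4-oxo-4H-chromen-2-yl]-2-methoxyphenyl acetate | COc1cc(-c2oc3c(OC)c(OCc4ccccc4)cc(OCc4ccccc4)c3c(=O)c2OC(C)=O)ccc1OC(C)=O
F8 | step 15 | 4-[3-(acetyloxy)-5,7-dihydroxy-8-methoxy-4-oxo-4H-chromen-2-yl]-2-methoxyphenyl acetate | COc1cc(-c2oc3c(OC)c(O)cc(O)c3c(=O)c2OC(C)=O)ccc1OC(C)=O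
F9 | step 15 | 4-{3-(acetyloxy)-5-hydroxy-8-methoxy-7-[(3-methylbut-2-en-1-yl)oxy]-4-oxo-4H-chromen-2-yl}-2-methoxyphenyl acetate | COc1cc(-c2oc3c(OC)c(OCC=C(C)C)cc(O)c3c(=O)c2OC(C)=O)ccc1OC(C)=O
F10 | step 10 | 2,4-bis(benzyloxy)-6-iodo-5-methoxybenzoic acid | O=C(O)c1c(I)c(OC)c(OCc2ccccc2)cc1OCc1ccccc1
F11 | step 10 | 2,4-bis(benzyloxy)-6-iodo-5-methoxybenzoyl chloride | O=C(Cl)c1c(I)c(OC)c(OCc2ccccc2)cc1OCc1ccccc1
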